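**Retrosynthetic overview**

1. Numbering: ring C1 (ketone), C2 (bearing C7H2OAc), C3, C4 (carbinol), C5 (quaternary oxirane carbon), C6 (oxirane CH); chain C1'–C11'. The route rests on the C1' carbinol, which lies between C5 of the cyclohexenone–oxirane bicycle and the E-trisubstituted C2'=C3' alkene that opens the labile triene. C3'–CH3 and C1'–C2' are therefore disconnected last, back to a C1' aldehyde and a terminal alkyne.
2. Core: arene 1 supplies C1–C6 and C1'. Its phenol 8 is dearomatised to quinone monoketal 9, in which C1 is masked so that only the C4 carbonyl is free (a symmetric quinone epoxide would offer the hydride two carbonyls). Oxirane formation (10), C4 reduction, protecting-group changes and oxidation lead to aldehyde 16.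
3. Chain: 17 and 18 give enyne 21 (C2' and C4'–C11' with their methyl groups).
4. Union: 21, 22 and 16 give 25 in one flask (methylalumination, then alkenyl transfer to C1'); desilylation gives 26.
5. Ring order: the six-membered ring is the benzene ring of 1 and is never opened; the oxirane is closed in step 6; no ring forms afterwards.

Key step: step 15

Assumption: step 6 uses the enantiomer of diisopropyl tartrate that steers the peroxide to the ring face drawn for 10; the sense is to be checked on 11 by MTPA ester analysis.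

**Route**

Step 1
Reactants: 1 4-bromo-2,5-dimethoxybenzaldehyde
Product: 2 4-bromo-2-hydroxy-5-methoxybenzaldehyde
Conditions: BCl3 (1.2 equiv), CH2Cl2, −78 → 0 °C; H2O
Reagents that add atoms: none
Why: Chelation-directed Lewis acid ether cleavage, in which BCl3 bound to the formyl oxygen removes only the methyl group of the ortho methoxy group, the other methoxy group having no carbonyl neighbour.

Step 2
Reactants: 2 4-bromo-2-hydroxy-5-methoxybenzaldehyde
Product: 3 5-bromo-2-(hydroxymethyl)-4-methoxyphenol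
Conditions: NaBH4, MeOH–THF, 0 °C
Reagents that add atoms: none
Why: Borohydride reduction of the aldehyde, to which the aryl bromide and the aryl ether are inert; this carbon becomes C1'.

Step 3
Reactants: 3 5-bromo-2-(hydroxymethyl)-4-methoxyphenol
Product: 5 5-bromo-4-methoxy-2-{[(4-methoxybenzyl)oxy]methyl}phenol, via disodium dianion 4 (not isolated)
Conditions: NaH (2.2 equiv), DMF, 0 °C; PMBCl (1.0 equiv), Bu4NI (cat.), 0 °C → rt; H2O
Reagents that add atoms: 4-methoxybenzyl chloride (PMBCl), COc1ccc(CCl)cc1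
Why: Williamson etherification of dianion 4, in which the benzylic alkoxide is far more basic and nucleophilic than the phenoxide, so that one equivalent of PMBCl should be taken up at the CH2O oxygen and the phenol is recovered on work-up.

Step 4
Reactants: 5 5-bromo-4-methoxy-2-{[(4-methoxybenzyl)oxy]methyl}phenol
Product: 8 5-(hydroxymethyl)-4-methoxy-2-{[(4-methoxybenzyl)oxy]methyl}phenol, via aryllithium 6 (not isolated), via aldehyde 7 (not isolated)
Conditions: n-BuLi (2.3 equiv), THF, −78 °C; DMF, −78 → 0 °C; then MeOH, NaBH4, 0 °C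
Reagents that add atoms: N,N-dimethylformamide (DMF), CN(C)C=O
Why: Bromine–lithium exchange on the lithium phenoxide gives aryllithium 6, which is formylated by DMF (Bouveault aldehyde synthesis), and aldehyde 7 is reduced by borohydride in the same flask; the new carbon becomes C7.

Step 5
Reactants: 8 5-(hydroxymethyl)-4-methoxy-2-{[(4-methoxybenzyl)oxy]methyl}phenol
Product: 9 5-(hydroxymethyl)-4,4-dimethoxy-2-{[(4-methoxybenzyl)oxy]methyl}cyclohexa-2,5-dien-1-one
Conditions: PhI(OAc)2 (1.1 equiv), MeOH, 0 °C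
Reagents that add atoms: methanol, CO
Why: Hypervalent-iodine oxidative dearomatisation of a para-methoxyphenol in methanol, which turns the phenol carbon into the C4 carbonyl and the anisole carbon into the C1 dimethyl ketal and so decides which carbonyl is free for step 7.

Step 6
Reactants: 9 5-(hydroxymethyl)-4,4-dimethoxy-2-{[(4-methoxybenzyl)oxy]methyl}cyclohexa-2,5-dien-1-one
Product: 10 (1S,6R)-4-(hydroxymethyl)-5,5-dimethoxy-1-{[(4-methoxybenzyl)oxy]methyl}-7-oxabicyclo[4.1.0]hept-3-en-2-one
Conditions: Ph3COOH (2 equiv), NaN(SiMe3)2 (3 equiv), diisopropyl tartrate (2 equiv, using the enantiomer that gives 10), toluene, −78 → −40 °C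
Reagents that add atoms: trityl hydroperoxide, OOC(c1ccccc1)(c1ccccc1)c1ccccc1
Why: Weitz–Scheffer-type nucleophilic epoxidation, tartrate-mediated and directed by the sodium alkoxide of the C7 hydroxymethyl group, in which the peroxide adds to C6 (the only unsubstituted β-carbon), the enolate closes the oxirane at C5 (3-exo-tet), and the tartrate–alkoxide–peroxide aggregate selects the ring face and thereby sets C5 and C6 together.

Step 7
Reactants: 10 (1S,6R)-4-(hydroxymethyl)-5,5-dimethoxy-1-{[(4-methoxybenzyl)oxy]methyl}-7-oxabicyclo[4.1.0]hept-3-en-2-one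
Product: 11 (1R,2S,6R)-4-(hydroxymethyl)-5,5-dimethoxy-1-{[(4-methoxybenzyl)oxy]methyl}-7-oxabicyclo[4.1.0]hept-3-en-2-ol
Conditions: iBu2AlH (3.2 equiv), THF, −78 °C; aq. KNaC4H4O6 (potassium sodium tartrate)
Reagents that add atoms: none
Why: 1,2-Reduction of the enone carbonyl by an aluminium hydride coordinated to the oxirane oxygen, so that hydride enters C4 from the oxirane face, which is also the face away from the C5 CH2OPMB arm, and the new hydroxyl should stand trans to the oxirane oxygen (4S), while C1 stays protected as the ketal.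

Step 8
Reactants: 11 (1R,2S,6R)-4-(hydroxymethyl)-5,5-dimethoxy-1-{[(4-methoxybenzyl)oxy]methyl}-7-oxabicyclo[4.1.0]hept-3-en-2-ol
Product: 12 [(1R,5S,6R)-5-hydroxy-2,2-dimethoxy-6-{[(4-methoxybenzyl)oxy]methyl}-7-oxabicyclo[4.1.0]hept-3-en-3-yl]methyl acetate
Conditions: Ac2O (1.05 equiv), pyridine, CH2Cl2, −20 → 0 °C
Reagents that add atoms: acetic anhydride, CC(=O)OC(C)=O
Why: Selective O-acylation, the primary allylic C7 hydroxyl reacting much faster than the secondary C4 hydroxyl, which is flanked by the quaternary C5.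

Step 9
Reactants: 12 [(1R,5S,6R)-5-hydroxy-2,2-dimethoxy-6-{[(4-methoxybenzyl)oxy]methyl}-7-oxabicyclo[4.1.0]hept-3-en-3-yl]methyl acetate
Product: 13 [(1R,5S,6S)-5-{[tert-butyl(dimethyl)silyl]oxy}-2,2-dimethoxy-6-{[(4-methoxybenzyl)oxy]methyl}-7-oxabicyclo[4.1.0]hept-3-en-3-yl]methyl acetate
Conditions: TBSOTf (1.5 equiv), 2,6-lutidine, CH2Cl2, −78 → 0 °C
Reagents that add atoms: tert-butyldimethylsilyl triflate (TBSOTf), CC(C)(C)[Si](C)(C)OS(=O)(=O)C(F)(F)F
Why: O-Silylation of the hindered secondary alcohol with a silyl triflate, the bulky and weakly Lewis-basic silyl ether being chosen so that O4 cannot act as a chelating donor in step 15.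

Step 10
Reactants: 13 [(1R,5S,6S)-5-{[tert-butyl(dimethyl)silyl]oxy}-2,2-dimethoxy-6-{[(4-methoxybenzyl)oxy]methyl}-7-oxabicyclo[4.1.0]hept-3-en-3-yl]methyl acetate
Product: 14 [(1R,5S,6S)-5-{[tert-butyl(dimethyl)silyl]oxy}-6-{[(4-methoxybenzyl)oxy]methyl}-2-oxo-7-oxabicyclo[4.1.0]hept-3-en-3-yl]methyl acetate
Conditions: PPTS (0.2 equiv), acetone–H2O (10:1), 45 °C
Reagents that add atoms: water, O
Why: Acid-catalysed hydrolysis of the allylic dimethyl ketal (its oxocarbenium ion is conjugated with C2=C3), which the hindered secondary silyl ether, the benzyl-type ether, the acetate and the oxirane should tolerate under this weak acid.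

Step 11
Reactants: 14 [(1R,5S,6S)-5-{[tert-butyl(dimethyl)silyl]oxy}-6-{[(4-methoxybenzyl)oxy]methyl}-2-oxo-7-oxabicyclo[4.1.0]hept-3-en-3-yl]methyl acetate
Product: 15 [(1R,5S,6S)-5-{[tert-butyl(dimethyl)silyl]oxy}-6-(hydroxymethyl)-2-oxo-7-oxabicyclo[4.1.0]hept-3-en-3-yl]methyl acetate
Conditions: DDQ (1.3 equiv), CH2Cl2–aq. NaH2PO4/Na2HPO4 (pH 7), 10:1, 0 °C → rt
Reagents that add atoms: none
Why: Oxidative cleavage of the 4-methoxybenzyl ether by DDQ (hydride abstraction, then hydrolysis of the oxocarbenium ion), which leaves the electron-poor enone, the acetate, the silyl ether and the oxirane untouched.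

Step 12
Reactants: 15 [(1R,5S,6S)-5-{[tert-butyl(dimethyl)silyl]oxy}-6-(hydroxymethyl)-2-oxo-7-oxabicyclo[4.1.0]hept-3-en-3-yl]methyl acetate
Product: 16 [(1R,5S,6S)-5-{[tert-butyl(dimethyl)silyl]oxy}-6-formyl-2-oxo-7-oxabicyclo[4.1.0]hept-3-en-3-yl]methyl acetate
Conditions: Dess–Martin periodinane (1.5 equiv), CH2Cl2, 0 °C → rt
Reagents that add atoms: none
Why: Dess–Martin oxidation of the neopentyl-type primary alcohol under non-basic conditions, giving an aldehyde that has no α-hydrogen (C5 is quaternary) and so cannot enolise or epimerise.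

Step 13
Reactants: 17 1-(trimethylsilyl)propyne; 18 geranyl bromide
Product: 20 [(5E)-6,10-dimethylundeca-5,9-dien-1-yn-1-yl](trimethyl)silane, via propargyllithium 19 (not isolated)
Conditions: 17, n-BuLi (1.05 equiv), THF, −78 → −20 °C; then 18, −78 °C → rt
Reagents that add atoms: none
Why: Propargylation by SN2 alkylation, in which lithiation of 17 at the methyl group gives propargyl anion 19 that displaces the primary allylic bromide at carbon, the silyl group blocking the alkyne terminus and the E alkene of the geranyl unit being untouched.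

Step 14
Reactants: 20 [(5E)-6,10-dimethylundeca-5,9-dien-1-yn-1-yl](trimethyl)silane
Product: 21 (5E)-6,10-dimethylundeca-5,9-dien-1-yne
Conditions: K2CO3 (cat.), MeOH, rt
Reagents that add atoms: none
Why: Base-catalysed protiodesilylation of the alkynylsilane by methanolysis.

Step 15
Reactants: 21 (5E)-6,10-dimethylundeca-5,9-dien-1-yne; 22 trimethylaluminium; 16 [(1R,5S,6S)-5-{[tert-butyl(dimethyl)silyl]oxy}-6-formyl-2-oxo-7-oxabicyclo[4.1.0]hept-3-en-3-yl]methyl acetate
Product: 25 [(1R,5S,6S)-5-{[tert-butyl(dimethyl)silyl]oxy}-6-[(1S,2E,6E)-1-hydroxy-3,7,11-trimethyldodeca-2,6,10-trien-1-yl]-2-oxo-7-oxabicyclo[4.1.0]hept-3-en-3-yl]methyl acetate, via alkenylalane 23 (not isolated), via aluminium alkoxide 24 (not isolated)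
Conditions: 21, AlMe3 (2.5 equiv), Cp2ZrCl2 (0.25 equiv), CH2Cl2, 0 °C → rt; excess AlMe3 and solvent removed in vacuo; residue in CH2Cl2–hexane, 16 added at −78 °C; aq. KNaC4H4O6
Reagents that add atoms: trimethylaluminium (AlMe3, compound 22), C[Al](C)C
Why: Cp2ZrCl2 (tetravalent zirconium) and AlMe3 form a methylzirconium–aluminium species that adds CH3 and metal syn across the terminal alkyne of 21, CH3 to the internal carbon (future C3') and the metal, ending on aluminium, to the terminal carbon (future C2'), which fixes the 2'E geometry in alane 23. Once the excess AlMe3 has been stripped off, 23 binds the formyl oxygen of 16 and transfers its alkenyl group, which migrates faster than methyl, to C1' with retention of alkene geometry, giving alkoxide 24 and, on work-up, 25. The closest known reaction type is the zirconium-catalysed methylalumination of a terminal alkyne (Negishi carboalumination) followed by 1,2-addition of the alkenylalane to an aldehyde, and no ring is closed in this step. The new stereocentre C1' is set by substrate control: aluminium bridges the formyl oxygen and the oxirane oxygen on C5, which holds C1'=O syn to the C5–O bond, and the alkenyl group then enters from the side of the oxirane CH (C6), away from C4 and its silyloxy group, which should give 1'S. The step needs chemoselectivity for the aldehyde and this facial selectivity: the cyclohexenone is locked s-trans and cannot undergo cyclic conjugate alkenyl transfer, its ketone, the acetate and the oxirane are slower electrophiles at −78 °C, C5 is quaternary so the aldehyde cannot enolise, and the bulky, poorly coordinating silyl ether on O4 together with the donor-free solvent leaves the oxirane oxygen as the only chelating partner.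

Step 16
Reactants: 25 [(1R,5S,6S)-5-{[tert-butyl(dimethyl)silyl]oxy}-6-[(1S,2E,6E)-1-hydroxy-3,7,11-trimethyldodeca-2,6,10-trien-1-yl]-2-oxo-7-oxabicyclo[4.1.0]hept-3-en-3-yl]methyl acetate
Product: 26 [(1R,5S,6R)-5-hydroxy-6-[(1S,2E,6E)-1-hydroxy-3,7,11-trimethyldodeca-2,6,10-trien-1-yl]-2-oxo-7-oxabicyclo[4.1.0]hept-3-en-3-yl]methyl acetate
Conditions: HF·pyridine, pyridine, THF, 0 °C → rt
Reagents that add atoms: none
Why: Fluoride-mediated silyl ether cleavage driven by Si–F bond formation, with pyridine buffering so that the allylic C1' alcohol, the oxirane, the acetate and the triene should not suffer acid- or base-induced change.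

**Compound list**

Locants in the names of 10–16, 25 and 26 are those of the 7-oxabicyclo[4.1.0]heptene skeleton. The descriptor at the quaternary oxirane carbon switches between R and S along the series only because substituent priorities change; the spatial arrangement is the same throughout.

1 | 4-bromo-2,5-dimethoxybenzaldehyde | COc1cc(C=O)c(OC)cc1Br | starting material
2 | 4-bromo-2-hydroxy-5-methoxybenzaldehyde | COc1cc(C=O)c(O)cc1Br | intermediate
3 | 5-bromo-2-(hydroxymethyl)-4-methoxyphenol | COc1cc(CO)c(O)cc1Br | intermediate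
4 | disodium dianion of 3 (sodium phenoxide and sodium benzylic alkoxide) | [Na+].[Na+].COc1cc(C[O-])c([O-])cc1Br | intermediate
5 | 5-bromo-4-methoxy-2-{[(4-methoxybenzyl)oxy]methyl}phenol | COc1ccc(COCc2cc(OC)c(Br)cc2O)cc1 | intermediate
6 | lithium 5-lithio-4-methoxy-2-{[(4-methoxybenzyl)oxy]methyl}phenoxide | [Li]Oc1cc([Li])c(OC)cc1COCc1ccc(OC)cc1 | intermediate
7 | 5-hydroxy-2-methoxy-4-{[(4-methoxybenzyl)oxy]methyl}benzaldehyde | O=Cc1cc(O)c(COCc2ccc(OC)cc2)cc1OC | intermediate
8 | 5-(hydroxymethyl)-4-methoxy-2-{[(4-methoxybenzyl)oxy]methyl}phenol | OCc1cc(O)c(COCc2ccc(OC)cc2)cc1OC | intermediate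
9 | 5-(hydroxymethyl)-4,4-dimethoxy-2-{[(4-methoxybenzyl)oxy]methyl}cyclohexa-2,5-dien-1-one | COc1ccc(COCC2=CC(OC)(OC)C(CO)=CC2=O)cc1 | intermediate
10 | (1S,6R)-4-(hydroxymethyl)-5,5-dimethoxy-1-{[(4-methoxybenzyl)oxy]methyl}-7-oxabicyclo[4.1.0]hept-3-en-2-one | OCC1=CC(=O)[C@@]2(COCc3ccc(OC)cc3)O[C@H]2C1(OC)OC | intermediate
11 | (1R,2S,6R)-4-(hydroxymethyl)-5,5-dimethoxy-1-{[(4-methoxybenzyl)oxy]methyl}-7-oxabicyclo[4.1.0]hept-3-en-2-ol (hydroxyl trans to the oxirane oxygen) | OCC1=C[C@H](O)[C@@]2(COCc3ccc(OC)cc3)O[C@H]2C1(OC)OC | intermediate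
12 | [(1R,5S,6R)-5-hydroxy-2,2-dimethoxy-6-{[(4-methoxybenzyl)oxy]methyl}-7-oxabicyclo[4.1.0]hept-3-en-3-yl]methyl acetate | CC(=O)OCC1=C[C@H](O)[C@@]2(COCc3ccc(OC)cc3)O[C@H]2C1(OC)OC | intermediate
13 | [(1R,5S,6S)-5-{[tert-butyl(dimethyl)silyl]oxy}-2,2-dimethoxy-6-{[(4-methoxybenzyl)oxy]methyl}-7-oxabicyclo[4.1.0]hept-3-en-3-yl]methyl acetate | CC(=O)OCC1=C[C@H](O[Si](C)(C)C(C)(C)C)[C@@]2(COCc3ccc(OC)cc3)O[C@H]2C1(OC)OC | intermediate
14 | [(1R,5S,6S)-5-{[tert-butyl(dimethyl)silyl]oxy}-6-{[(4-methoxybenzyl)oxy]methyl}-2-oxo-7-oxabicyclo[4.1.0]hept-3-en-3-yl]methyl acetate | CC(=O)OCC1=C[C@H](O[Si](C)(C)C(C)(C)C)[C@@]2(COCc3ccc(OC)cc3)O[C@H]2C1=O | intermediate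
15 | [(1R,5S,6S)-5-{[tert-butyl(dimethyl)silyl]oxy}-6-(hydroxymethyl)-2-oxo-7-oxabicyclo[4.1.0]hept-3-en-3-yl]methyl acetate | CC(=O)OCC1=C[C@H](O[Si](C)(C)C(C)(C)C)[C@@]2(CO)O[C@H]2C1=O | intermediate
16 | [(1R,5S,6S)-5-{[tert-butyl(dimethyl)silyl]oxy}-6-formyl-2-oxo-7-oxabicyclo[4.1.0]hept-3-en-3-yl]methyl acetate (epoxyquinol C1' aldehyde) | CC(=O)OCC1=C[C@H](O[Si](C)(C)C(C)(C)C)[C@@]2(C=O)O[C@H]2C1=O | intermediate
17 | 1-(trimethylsilyl)propyne | CC#C[Si](C)(C)C | starting material
18 | geranyl bromide, (2E)-1-bromo-3,7-dimethylocta-2,6-diene | CC(C)=CCC/C(C)=C/CBr | starting material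
19 | 3-(trimethylsilyl)prop-2-yn-1-yllithium | [Li]CC#C[Si](C)(C)C | intermediate
20 | [(5E)-6,10-dimethylundeca-5,9-dien-1-yn-1-yl](trimethyl)silane | C[Si](C)(C)C#CCC/C=C(\C)CCC=C(C)C | intermediate
21 | (5E)-6,10-dimethylundeca-5,9-dien-1-yne | C#CCC/C=C(\C)CCC=C(C)C | intermediate
22 | trimethylaluminium | C[Al](C)C | starting material
23 | dimethyl[(1E,5E)-2,6,10-trimethylundeca-1,5,9-trien-1-yl]alane | C[Al](C)/C=C(\C)CC/C=C(\C)CCC=C(C)C | intermediate
24 | dimethylaluminium O1'-alkoxide of 25 | CC(=O)OCC1=C[C@H](O[Si](C)(C)C(C)(C)C)[C@@]2([C@@H](O[Al](C)C)/C=C(\C)CC/C=C(\C)CCC=C(C)C)O[C@H]2C1=O | intermediate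
25 | [(1R,5S,6S)-5-{[tert-butyl(dimethyl)silyl]oxy}-6-[(1S,2E,6E)-1-hydroxy-3,7,11-trimethyldodeca-2,6,10-trien-1-yl]-2-oxo-7-oxabicyclo[4.1.0]hept-3-en-3-yl]methyl acetate | CC(=O)OCC1=C[C@H](O[Si](C)(C)C(C)(C)C)[C@@]2([C@@H](O)/C=C(\C)CC/C=C(\C)CCC=C(C)C)O[C@H]2C1=O | intermediate
26 | [(1R,5S,6R)-5-hydroxy-6-[(1S,2E,6E)-1-hydroxy-3,7,11-trimethyldodeca-2,6,10-trien-1-yl]-2-oxo-7-oxabicyclo[4.1.0]hept-3-en-3-yl]methyl acetate | CC(=O)OCC1=C[C@H](O)[C@@]2([C@@H](O)/C=C(\C)CC/C=C(\C)CCC=C(C)C)O[C@H]2C1=O | target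

**Step count and risk**

Total step count: 16. Longest linear sequence: 14 steps (steps 1–12, 15 and 16); the enyne branch is steps 13 and 14.

Steps most likely to fail:

Step 15. Chelation by aluminium may be incomplete, so that the non-chelated rotamer reacts and the 1'R epimer forms. Methyl transfer or Lewis-acid opening of the oxirane may also compete with alkenyl transfer. The fallback sets out from enyne 21 and aldehyde 16. Methylalumination as in step 15 followed by iodinolysis (I2, THF, −30 °C) gives (1E,5E)-1-iodo-2,6,10-trimethylundeca-1,5,9-triene F1. Iodine–lithium exchange (t-BuLi, Et2O, −78 °C) and transmetalation with MgBr2·OEt2 give the alkenylmagnesium bromide F2. F2 is added at −78 °C to 16 that has been precomplexed with MgBr2·OEt2 in CH2Cl2, so that a magnesium chelate of the formyl and oxirane oxygens, formed before the nucleophile arrives, fixes the rotamer. The fallback comes back to the route at 25.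

Step 6. Enantiofacial control by the tartrate aggregate may be incomplete for this substitution pattern, or peroxide addition at the substituted alkene may be slow. The fallback sets out from 9. Racemic Weitz–Scheffer epoxidation (t-BuOOH, DBU, CH2Cl2, 0 °C) gives the racemic epoxide F3. Esterification of its primary hydroxyl with (S)-methoxy(phenyl)acetic acid (carbodiimide, DMAP) gives the diastereomeric esters F4 and F5, which are separated by chromatography or crystallisation. Methanolysis of F4 (K2CO3, MeOH, 0 °C) releases enantiopure 10, where the route is rejoined.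

Step 7. Hydride may be delivered from the face of the C5 arm instead of the oxirane face, giving the C4 epimer. The fallback sets out from 10 and corrects the centre by inversion instead of by reduction. The epimeric diol F6 is acetylated at the primary hydroxyl as in step 8 to give the acetate F7. A Mitsunobu reaction (4-nitrobenzoic acid, PPh3, diisopropyl azodicarboxylate, toluene, 0 °C → rt) inverts C4 and gives the 4-nitrobenzoate F8. Methanolysis of both esters (K2CO3, MeOH) returns diol 11, where the route is rejoined at step 8.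

Further compounds
F1 | step 15 | (1E,5E)-1-iodo-2,6,10-trimethylundeca-1,5,9-triene | I/C=C(\C)CC/C=C(\C)CCC=C(C)C
F2 | step 15 | bromo[(1E,5E)-2,6,10-trimethylundeca-1,5,9-trien-1-yl]magnesium | Br[Mg]/C=C(\C)CC/C=C(\C)CCC=C(C)C
F3 | step 6 | racemic 4-(hydroxymethyl)-5,5-dimethoxy-1-{[(4-methoxybenzyl)oxy]methyl}-7-oxabicyclo[4.1.0]hept-3-en-2-one | OCC1=CC(=O)C2(COCc3ccc(OC)cc3)OC2C1(OC)OC
F4 | step 6 | (2S)-methoxy(phenyl)acetate ester of 10 at the primary hydroxyl | CO[C@H](C(=O)OCC1=CC(=O)[C@@]2(COCc3ccc(OC)cc3)O[C@H]2C1(OC)OC)c1ccccc1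
F5 | step 6 | (2S)-methoxy(phenyl)acetate ester of the enantiomer of 10 | CO[C@H](C(=O)OCC1=CC(=O)[C@]2(COCc3ccc(OC)cc3)O[C@@H]2C1(OC)OC)c1ccccc1
F6 | step 7 | C4 epimer of 11 (hydroxyl cis to the oxirane oxygen) | OCC1=C[C@@H](O)[C@@]2(COCc3ccc(OC)cc3)O[C@H]2C1(OC)OC
F7 | step 7 | C4 epimer of 12 | CC(=O)OCC1=C[C@@H](O)[C@@]2(COCc3ccc(OC)cc3)O[C@H]2C1(OC)OC
F8 | step 7 | 4-nitrobenzoate of 12 at O4 (C4 inverted, ester trans to the oxirane oxygen) | CC(=O)OCC1=C[C@H](OC(=O)c3ccc(cc3)[N+](=O)[O-])[C@@]2(COCc4ccc(OC)cc4)O[C@H]2C1(OC)OC
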